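Readings and results are simulated with constants of no real substance; noise was put on by code.

At early times the books of the starting material, the limiting reagent, have few entries: free catalyst turns it into intermediate, second catalyst with partner turns intermediate into target, and free catalyst with partner turns target into over-reaction product.

| setting | theta | epsilon | noon | winter |
|---|---|---|---|---|
| starting material | 0.050 M | 0.050 M | 0.050 M | 0.050 M |
| partner | 1.1 equiv | 1.1 equiv | 1.10 equiv | 1.10 equiv |
| free catalyst | 0.63 mol% | 0.92 mol% | 1 mol% | 1.5 mol% |
| second catalyst | 0.079 mol% | 0.079 mol% | 0.079 mol% | 0.079 mol% |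
| remark | run made earlier | run made earlier |  |  |
| time |  |  | 2.0 min | 2.0 min |

| run | time / s | intermediate / % | over-reaction product / % | target / % | starting material / % |
|---|---|---|---|---|---|
| theta | 10.0 | 21.7 | 0.2 | 12.4 | 66.9 |
| theta | 20.0 | 23.9 | 0.2 | 31.0 | 44.4 |
| theta | 30.0 | 23.8 | 0 | 46.2 | 29.8 |
| theta | 60.0 | 16.8 | 1.1 | 73.3 | 7.8 |
| theta | 120 | 8.3 | 1.6 | 89.2 | 1.7 |
| epsilon | 10.0 | 28.1 | 0.4 | 16.4 | 56.3 |
| epsilon | 30.0 | 27.6 | 0.3 | 54.1 | 15.8 |
| epsilon | 60.0 | 17.0 | 0.8 | 79.3 | 2.7 |
| epsilon | 80.0 | 12.5 | 1.2 | 84.3 | 0.8 |
| epsilon | 120 | 6.3 | 2.3 | 91.4 | 0 |

(readings scatter by 0.5 percentage points)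

1. which of these there is most of at the end, counted by the starting material in it, noon (starting material / over-reaction product / target / intermediate)
2. which of these there is most of at the end, counted by the starting material in it, winter (starting material / over-reaction product / target / intermediate)
3. the largest of these amounts at the end, in percent of the starting material charged, noon
4. the largest of these amounts at the end, in percent of the starting material charged, winter

Open the starting-material entry first. Epsilon kept 2.7% at 60.0 s, a first-order lifetime of 16.6 s. Scaled by loading, that is 15.3 s at noon, leaving about 0.0392% at 2.0 min.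

The intermediate entry stays open longest. Each target costs one partner, so free partner, as a fraction of the charge, is roughly the excess 0.100 plus the intermediate still standing. Once starting material has nearly gone, the ratio of intermediate plus excess to intermediate should grow exponentially, and its time constant is the tail time. Epsilon's fall from 17.0% to 6.3% between 60.0 s and 120 s gives 123 s, about as long as the asked 2.0 min and longer than the lifetime at noon. Noon and winter share epsilon's second catalyst and excess, but they differ from it in free catalyst, and at 120 s theta, with less free catalyst than epsilon, read 8.3% against epsilon's 6.3%. So epsilon's 6.3% goes into my books for both flasks only as a rough entry, uncertain by about the 2 percentage points between those readings.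

Over-reaction product I scale from epsilon by loading: 2.50% at noon and 3.75% at winter. My books close with target at 91.2% and 90.0%.

The forecast names target for noon and target for winter, at 91.5% and 90.2%, a little above mine, and says of the second step “so this step slows as partner runs out”.

    partner + free catalyst + target → free catalyst + over-reaction product (k = 31.3 M⁻² s⁻¹)
    partner + second catalyst + intermediate → second catalyst + target (k = 46500 M⁻² s⁻¹)
    starting material + free catalyst → free catalyst + intermediate (k = 129 M⁻¹ s⁻¹)

Noon gives target 91.4% and winter 91.3%, ahead of intermediate at 6.65% and 5.98%. Target's half-life by over-reaction alone, the other concentrations as charged at noon, is 13 min, longer than 2.0 min. Run the tail time from 1.00 min: noon's 16.8% should reach 6.26%, and the flask holds 6.65%; winter's 15.2% should reach 5.88%, and it holds 5.98%. The neighbour flask, winter with 0.280 equiv of partner, ends with intermediate at 72.1% and target at 27.8%.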